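How much open intermediate stands after the set time, as free catalyst doubles along the row of flasks?

* amount of open intermediate at the end, in percent of the substrate charged for south-east, west, north, north-west, east, in this order
* how that number moves from the first to the last of them (rises all the way / falls, then rises / falls all the way / rises, then falls / hardly changes)

in all of them: substrate 0.050 M
- Wednesday's: reagent 0.10 M; free catalyst 0.22 mM; run made earlier
- Monday's: reagent 0.10 M; free catalyst 3.9 mM; run made earlier
- south-east: reagent 0.100 M; free catalyst 0.15 mM; time 15 h
- west: reagent 0.100 M; free catalyst 0.30 mM; time 15 h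
- north: reagent 0.100 M; free catalyst 0.60 mM; time 15 h
- north-west: reagent 0.100 M; free catalyst 1.2 mM; time 15 h
- east: reagent 0.100 M; free catalyst 2.5 mM; time 15 h

- Wednesday's (time / h: open intermediate / %, target / %): 1.00: 1.8, 0.3; 2.00: 3.1, 0; 3.00: 4.4, 0.6; 4.00: 5.8, 0.8; 5.00: 7.5, 0.6; 6.00: 8.1, 1.0; 8.00: 9.3, 1.6
- Monday's (time / h: open intermediate / %, target / %): 1.00: 12.8, 7.4; 2.00: 13.8, 17.3; 3.00: 13.7, 24.0; 4.00: 12.2, 28.4; 5.00: 10.3, 29.7; 6.00: 8.3, 29.7; 8.00: 5.4, 27.9

(scatter of a reading: 0.3 percentage points)

- "hardly changes" means that all values lie within two and a half points (for a concentration: within two and a half percent of the largest)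

Wednesday's and Monday's flasks had the same charges of substrate and reagent, and Monday's c(free catalyst) was 17.7 times Wednesday's, a shift of 1.25 in the decadic logarithm of time. The reckoning here treats that shift as the shift factor of a master curve: if catalyst speeds these flasks without changing their path, a reading at time t belongs at t·c(free catalyst)/c(free catalyst, Monday) on Monday's curve. For south-east at the end this gives 0.577 h; the quantity is called Monday's clock.

In the first instants, up to Monday's clock 0.451 h, Wednesday's flask shows the scene: substrate opens, and at 8.00 h that flask holds 9.3% of open intermediate against 1.6% of target. In the middle, Monday's flask reads 13.8% of open intermediate at 2.00 h, 13.7% at 3.00 h and 12.2% at 4.00 h, so the summit of these readings lies near the first of those times, while its target reads 17.3% at 2.00 h and 24.0% at 3.00 h. Later, Monday's open intermediate reads 8.3% at 6.00 h and 5.4% at 8.00 h, a read decay of 0.215 h⁻¹, and the reckoning here carries that decay on to the far end of the row.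

Doubling the catalyst, twice, moves a flask 0.301 along the logarithmic axis. At the end, south-east reads 0.577 h, between Wednesday's last point and Monday's first; west reads 1.15 h, north 2.31 h, north-west 4.62 h, and east 9.62 h, past Monday's last reading. Straight interpolation gives 10.1%, 13.0%, 13.8% and 11.0%, and the extended decay gives 3.81% for east.

The forecast is 10.5%, 13.2%, 13.9%, 11%, 3.8%, so rises, then falls, on the ground that “the curves should collapse onto catalyst × time”; at south-east it stands above this reckoning.

The flask gives 10.5%, 13.6%, 14.3%, 10.9%, 3.89%, so rises, then falls.

    substrate + free catalyst → free catalyst + open intermediate (k = 0.0262 L mol⁻¹ s⁻¹)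
    free catalyst + open intermediate ⇌ catalyst intermediate (K = 220 L mol⁻¹, k = 0.222 L mol⁻¹ s⁻¹)
    reagent + catalyst intermediate → free catalyst + target (k = 0.0121 L mol⁻¹ s⁻¹)
    target → over-reaction product (k = 7.70 × 10⁻⁵ s⁻¹)

The step from target to over-reaction product, which runs without catalyst, makes no difference to east's open intermediate. West at 7.50 h reads Monday's clock 0.577 h, the same as south-east's 0.577 h at 15.0 h, and west then holds 10.4% of open intermediate against south-east's 10.5%.

The runs were generated by integration for substances that don't exist; noise was put on by code.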